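**Plan**
1. Numbering follows the acid chain (C1 = CO2H; C3, C4, C6 = ring carbons; C7–C16 = side chain). Retrosynthetic cuts, in order: C2–C3 (acetate unit), the two C–O bonds of the peroxide (C3–O, C6–O), C9–C10 (phenylalkyl chain), and last C4–C5 together with C7–C8.
2. Enabling feature: C4 of the 1,2-dioxane ring and C8 of the side chain are both CH(CH3) centres, each one CH2 (C5, C7) away from C6. Drawn with C3 and C9 as carbonyl carbons both are S, so C3–C9 is a C2-symmetric 2,6-dimethyl-4-methyleneheptanedioyl unit with its axis through C6.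
3. Forward: two auxiliary-bearing propionyl enolates are alkylated on a 2-methylene-1,3-diiodide (C4–C5 and C7–C8). The arms are reduced, one of the two homotopic alcohols is tosylated and coupled with a C7 phenylalkyl Grignard reagent (C9–C10).
4. The only ring is made late: cobalt-catalysed hydroperoxysilylation puts the peroxide on C6 (the methylene carbon becomes the C6 methyl), C3 is oxidised to the aldehyde and closes the 1,2-dioxane as a methyl peroxyacetal. C1–C2 is then added at C3 and the ester is hydrolysed.
5. Stereochemistry: C4 and C8 come from the (R)-4-benzyloxazolidinone auxiliary (same sense twice). C3 comes from axial attack on the ring peroxycarbenium ion (3,4-cis). C6 is not controlled: it arises in a radical O2 capture with no facial bias, and the 6R epimer is isolated by chromatography of ester 15.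

Key step: step 2

Remark: O2 capture at the acyclic C6 radical is assumed to be unselective, so compounds 12–14 are carried as mixtures of C6 epimers.

**Step 1**
Reactants: 1 3-chloro-2-(chloromethyl)prop-1-ene
Product: 2 3-iodo-2-(iodomethyl)prop-1-ene
Conditions: NaI (2.5 equiv), acetone, rt, dark
Reagents that add atoms: sodium iodide, [Na+].[I-]
Why: Finkelstein halide exchange is driven by precipitation of NaCl from acetone and gives the more reactive bis-allylic iodide needed for enolate alkylation at low temperature.

**Step 2**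
Reactants: 3 (R)-4-benzyl-3-propionyloxazolidin-2-one (2.3 equiv); 2 3-iodo-2-(iodomethyl)prop-1-ene (1.0 equiv)
Product: 6 (4R,4'R)-3,3'-[(2S,6S)-2,6-dimethyl-4-methylideneheptanedioyl]bis(4-benzyloxazolidin-2-one), via sodium Z-enolate 4 (not isolated), via allylic iodide 5 (not isolated)
Conditions: NaN(SiMe3)2 (2.3 equiv), THF, −78 °C; then 2, −78 to −20 °C
Reagents that add atoms: none
Why: Deprotonation of 3 gives the sodium-chelated Z-enolate 4, which displaces iodide from 2 in an SN2 reaction; the allylic iodide 5 so formed is alkylated by a second enolate in the same flask, so the C4–C5 and C7–C8 bonds form in one operation. The closest known reaction type is the Evans alkylation of N-propionyl oxazolidinone enolates with allylic halides, here run in two directions on a 2-methylene-1,3-dihalide. No ring closes in this step. Both new stereocentres (C4 and C8) are controlled by the (R)-benzyl group of the auxiliary, which shields one face of the chelated enolate so that each alkylation gives the (S)-α-methyl imide. The step needs high facial selectivity twice and a complete second alkylation: the rigid chelate secures the first, and a single mismatched event gives a separable (2S,6R) diastereomer, so the C2-symmetric product is statistically enriched (Horeau principle); excess enolate secures the second, and SN2 and SN2' attack on 5 give the same product because the 2-methyleneallyl unit is symmetric.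

**Step 3**
Reactants: 6 (4R,4'R)-3,3'-[(2S,6S)-2,6-dimethyl-4-methylideneheptanedioyl]bis(4-benzyloxazolidin-2-one)
Product: 7 (2S,6S)-2,6-dimethyl-4-methylideneheptane-1,7-diol
Conditions: LiBH4, MeOH (additive), THF, 0 °C
Reagents that add atoms: none
Why: Reductive cleavage of N-acyl oxazolidinones with LiBH4 gives the primary alcohols without touching the α-stereocentres or the 1,1-disubstituted alkene and releases the auxiliary for recovery.

**Step 4**
Reactants: 7 (2S,6S)-2,6-dimethyl-4-methylideneheptane-1,7-diol
Product: 8 (2S,6S)-7-hydroxy-2,6-dimethyl-4-methylideneheptyl 4-methylbenzenesulfonate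
Conditions: TsCl (1.05 equiv), Ag2O (1.5 equiv), KI (0.2 equiv), CH2Cl2, 0 °C to rt
Reagents that add atoms: 4-methylbenzenesulfonyl chloride, Cc1ccc(cc1)S(Cl)(=O)=O
Why: The two hydroxyl groups of C2-symmetric 7 are homotopic, so Ag2O-mediated monosulfonylation of a symmetrical diol only has to stop after one tosylation to give a single compound.

**Step 5**
Reactants: 8 (2S,6S)-7-hydroxy-2,6-dimethyl-4-methylideneheptyl 4-methylbenzenesulfonate; 9 (7-bromoheptyl)benzene
Product: 11 (2S,6R)-2,6-dimethyl-4-methylidene-14-phenyltetradecan-1-ol, via Grignard reagent 10 (not isolated)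
Conditions: 9, Mg, THF, 40 °C; then 8, Li2CuCl4 (5 mol %), THF, −30 °C to rt (3 equiv of 10)
Reagents that add atoms: none
Why: Copper-catalysed Grignard cross-coupling of Kochi–Schlosser type displaces the primary tosylate in an sp3–sp3 coupling and forms C9–C10, the first equivalent of 10 masking the free hydroxyl as its magnesium alkoxide; no stereocentre is touched and the chain-bearing centre only changes its descriptor to R.

**Step 6**
Reactants: 11 (2S,6R)-2,6-dimethyl-4-methylidene-14-phenyltetradecan-1-ol
Product: 12 (2S,4RS,6R)-2,4,6-trimethyl-14-phenyl-4-[(triethylsilyl)peroxy]tetradecan-1-ol (C6 epimers of the target numbering)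
Conditions: Co(thd)2 [cobalt bis(2,2,6,6-tetramethylheptane-3,5-dionate)] (10 mol %), Et3SiH (2 equiv), O2 (1 atm), ClCH2CH2Cl, rt
Reagents that add atoms: dioxygen, O=O; triethylsilane, CC[SiH](CC)CC
Why: Isayama–Mukaiyama hydroperoxysilylation: a cobalt hydride transfers a hydrogen atom to the terminal alkene carbon, the tertiary C6 radical is trapped by O2 and the peroxyl is silylated, which installs the C6–O bond and turns the methylene into the C6 methyl; O2 capture by this acyclic radical is not expected to be face-selective, so both C6 epimers form and the 6R series is isolated at 15.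

**Step 7**
Reactants: 12 (2S,4RS,6R)-2,4,6-trimethyl-14-phenyl-4-[(triethylsilyl)peroxy]tetradecan-1-ol
Product: 13 (2S,4RS,6R)-2,4,6-trimethyl-14-phenyl-4-[(triethylsilyl)peroxy]tetradecanal
Conditions: Dess–Martin periodinane, pyridine, CH2Cl2, 0 °C to rt
Reagents that add atoms: none
Why: Dess–Martin oxidation converts the primary alcohol to the aldehyde under buffered, non-enolising conditions that leave the α-methyl stereocentre and the silyl peroxide intact.

**Step 8**
Reactants: 13 (2S,4RS,6R)-2,4,6-trimethyl-14-phenyl-4-[(triethylsilyl)peroxy]tetradecanal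
Product: 14 (4S,6RS)-3-methoxy-4,6-dimethyl-6-[(2R)-2-methyl-10-phenyldecyl]-1,2-dioxane (both anomers)
Conditions: TsOH·H2O (10 mol %), MeOH, 0 °C to rt
Reagents that add atoms: methanol, CO
Why: Acidic methanolysis removes the triethylsilyl group, the freed tertiary hydroperoxide adds to the aldehyde in a 6-exo-trig closure to the cyclic peroxyhemiacetal, and acid-catalysed acetalisation fixes it as the methyl peroxyacetal, whose anomeric configuration is irrelevant because C3 is ionised in the next step.

**Step 9**
Reactants: 14 (4S,6RS)-3-methoxy-4,6-dimethyl-6-[(2R)-2-methyl-10-phenyldecyl]-1,2-dioxane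
Product: 15 methyl 2-[(3S,4S,6R)-4,6-dimethyl-6-[(2R)-2-methyl-10-phenyldecyl]-1,2-dioxan-3-yl]acetate
Conditions: CH2=C(OMe)OSiMe3 (3 equiv), TiCl4 (1.1 equiv), CH2Cl2, −78 °C; chromatographic separation of the C6 epimer
Reagents that add atoms: 1-methoxy-1-(trimethylsilyloxy)ethene, C=C(OC)O[Si](C)(C)C
Why: Peroxycarbenium-mediated Mukaiyama-type substitution: TiCl4 ionises the exocyclic methoxy group and the silyl ketene acetal attacks the ring O=C3 cation along the axial trajectory of the half-chair that keeps the C4 methyl and the C6 arm pseudo-equatorial, which should give the 3,4-cis (3S) acetate, and the (3S,4S,6R) ester is separated from its C6 epimer at this stage.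

**Step 10**
Reactants: 15 methyl 2-[(3S,4S,6R)-4,6-dimethyl-6-[(2R)-2-methyl-10-phenyldecyl]-1,2-dioxan-3-yl]acetate
Product: 16 2-[(3S,4S,6R)-4,6-dimethyl-6-[(2R)-2-methyl-10-phenyldecyl]-1,2-dioxan-3-yl]acetic acid
Conditions: LiOH, THF/H2O (3:1), 0 °C; then 1 M HCl to pH 3
Reagents that add atoms: lithium hydroxide, [Li+].[OH-]
Why: Saponification of the methyl ester with LiOH at 0 °C followed by mild acidification should give the acid, since the dialkyl peroxide and all four stereocentres tolerate brief cold aqueous base.

**Compound list**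
1 | 3-chloro-2-(chloromethyl)prop-1-ene | C=C(CCl)CCl | starting material
2 | 3-iodo-2-(iodomethyl)prop-1-ene | C=C(CI)CI | intermediate
3 | (R)-4-benzyl-3-propionyloxazolidin-2-one | CCC(=O)N1[C@H](Cc2ccccc2)COC1=O | starting material
4 | sodium (Z)-1-[(4R)-4-benzyl-2-oxooxazolidin-3-yl]prop-1-en-1-olate (sodium Z-enolate of 3) | C/C=C(\[O-])N1[C@H](Cc2ccccc2)COC1=O.[Na+] | intermediate
5 | (R)-4-benzyl-3-[(S)-4-(iodomethyl)-2-methylpent-4-enoyl]oxazolidin-2-one | C=C(CI)C[C@H](C)C(=O)N1[C@H](Cc2ccccc2)COC1=O | intermediate
6 | (4R,4'R)-3,3'-[(2S,6S)-2,6-dimethyl-4-methylideneheptanedioyl]bis(4-benzyloxazolidin-2-one) | C=C(C[C@H](C)C(=O)N1[C@H](Cc2ccccc2)COC1=O)C[C@H](C)C(=O)N1[C@H](Cc2ccccc2)COC1=O | intermediate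
7 | (2S,6S)-2,6-dimethyl-4-methylideneheptane-1,7-diol | C=C(C[C@H](C)CO)C[C@H](C)CO | intermediate
8 | (2S,6S)-7-hydroxy-2,6-dimethyl-4-methylideneheptyl 4-methylbenzenesulfonate | C=C(C[C@H](C)CO)C[C@H](C)COS(=O)(=O)c1ccc(C)cc1 | intermediate
9 | (7-bromoheptyl)benzene | BrCCCCCCCc1ccccc1 | starting material
10 | (7-phenylheptyl)magnesium bromide | Br[Mg]CCCCCCCc1ccccc1 | intermediate
11 | (2S,6R)-2,6-dimethyl-4-methylidene-14-phenyltetradecan-1-ol | C=C(C[C@H](C)CO)C[C@H](C)CCCCCCCCc1ccccc1 | intermediate
12 | (2S,4RS,6R)-2,4,6-trimethyl-14-phenyl-4-[(triethylsilyl)peroxy]tetradecan-1-ol (epimers at the peroxide carbon) | CC(C[C@H](C)CO)(OO[Si](CC)(CC)CC)C[C@H](C)CCCCCCCCc1ccccc1 | intermediate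
13 | (2S,4RS,6R)-2,4,6-trimethyl-14-phenyl-4-[(triethylsilyl)peroxy]tetradecanal (epimers at the peroxide carbon) | CC(C[C@H](C)C=O)(OO[Si](CC)(CC)CC)C[C@H](C)CCCCCCCCc1ccccc1 | intermediate
14 | (4S,6RS)-3-methoxy-4,6-dimethyl-6-[(2R)-2-methyl-10-phenyldecyl]-1,2-dioxane (C6 epimers, both anomers) | C[C@H](CCCCCCCCc1ccccc1)CC1(C)C[C@H](C)C(OC)OO1 | intermediate
15 | methyl 2-[(3S,4S,6R)-4,6-dimethyl-6-[(2R)-2-methyl-10-phenyldecyl]-1,2-dioxan-3-yl]acetate | C[C@H](CCCCCCCCc1ccccc1)C[C@]1(C)C[C@H](C)[C@H](CC(=O)OC)OO1 | intermediate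
16 | 2-[(3S,4S,6R)-4,6-dimethyl-6-[(2R)-2-methyl-10-phenyldecyl]-1,2-dioxan-3-yl]acetic acid | C[C@H](CCCCCCCCc1ccccc1)C[C@]1(C)C[C@H](C)[C@H](CC(=O)O)OO1 | target

**Totals**
Total step count: 10.
Longest linear sequence: 10 steps (1 to 16); 3 enters at step 2 and 9 at step 5.

**Steps most likely to fail**

Step 6. The tertiary C6 radical is acyclic and captures O2 from both faces, so about half of the material is expected to end in the 6-epi series, and the epimers may be hard to separate before the ring is closed. The fallback closes the ring from the C3 side, so that the C6–O bond forms in a cyclic transition state. It sets out from 11 and comes back at 14. Alcohol 11 is oxidised (Dess–Martin periodinane, CH2Cl2) to (2S,6R)-2,6-dimethyl-4-methylidene-14-phenyltetradecanal F1. Peroxyacetalisation with urea·H2O2 and catalytic Sc(OTf)3 in MeOH gives (2S,6R)-1-methoxy-2,6-dimethyl-4-methylidene-14-phenyltetradecyl hydroperoxide F2 as a mixture at the acetal carbon. 6-exo iodoperoxidation with N-iodosuccinimide (CH2Cl2, −78 to 0 °C) should give (4S,6R)-6-(iodomethyl)-3-methoxy-4-methyl-6-[(2R)-2-methyl-10-phenyldecyl]-1,2-dioxane F3 through a chair transition state with the C4 methyl equatorial and the branched C7 arm anti to the C4–C5 bond, the iodonium-bearing methylene becoming axial; this preference is expected to be modest and would need to be checked. Radical deiodination (Bu3SnH in high concentration, Et3B/air, toluene, 0 °C) then gives 14 in the 6R series. Known weaknesses of this path are competing attack of the methoxy oxygen on the iodonium ion and epoxide-forming fragmentation of the β-peroxy radical.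

Step 9. The Lewis acid may heterolyse the tertiary C6–O bond and fragment the peroxide, the cation may lose the C4 proton, or attack may occur on the equatorial face and give the 3,4-trans ester. The fallback sets C3 by a reagent-controlled carbinol and an SN2 ring closure. It sets out from 13 and comes back at 16. Aldehyde 13 is allylated with the antipode of B-allyldiisopinocampheylborane that delivers the 4R carbinol (Et2O, −78 °C, ethanolamine work-up) to give (4R,5S,9R)-5,7,9-trimethyl-17-phenyl-7-[(triethylsilyl)peroxy]heptadec-1-en-4-ol F4. Mesylation (MsCl, Et3N, CH2Cl2, 0 °C) gives (4R,5S,9R)-5,7,9-trimethyl-17-phenyl-7-[(triethylsilyl)peroxy]heptadec-1-en-4-yl methanesulfonate F5. Bu4NF in THF at 0 °C removes the silyl group, and the peroxide anion displaces the mesylate in a 6-exo-tet closure with inversion to give (3S,4S,6R)-4,6-dimethyl-6-[(2R)-2-methyl-10-phenyldecyl]-3-(prop-2-en-1-yl)-1,2-dioxane F6, the C6 epimer being removed by chromatography here. Ozonolysis (O3, CH2Cl2, −78 °C; Me2S) gives 2-[(3S,4S,6R)-4,6-dimethyl-6-[(2R)-2-methyl-10-phenyldecyl]-1,2-dioxan-3-yl]acetaldehyde F7, and Pinnick oxidation (NaClO2, NaH2PO4, 2-methylbut-2-ene) gives 16.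

Step 10. Hydroxide may deprotonate C2 of the β-peroxy ester and open the ring by E1cB elimination of the peroxide, which would erode C3 on re-closure or destroy the peroxide. The fallback avoids both the ester and the basic step. It sets out from 14 and comes back at 16: 14 is treated with 1,1-bis(trimethylsilyloxy)ethene and TiCl4 (CH2Cl2, −78 °C), the silyl ester is hydrolysed on aqueous work-up, and the acid 16 is obtained directly. The C6 epimers are then separated as the acids by reversed-phase HPLC.

**Further compounds**
F1 | step 6 | (2S,6R)-2,6-dimethyl-4-methylidene-14-phenyltetradecanal | C=C(C[C@H](C)C=O)C[C@H](C)CCCCCCCCc1ccccc1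
F2 | step 6 | (2S,6R)-1-methoxy-2,6-dimethyl-4-methylidene-14-phenyltetradecyl hydroperoxide | C=C(C[C@H](C)C(OC)OO)C[C@H](C)CCCCCCCCc1ccccc1
F3 | step 6 | (4S,6R)-6-(iodomethyl)-3-methoxy-4-methyl-6-[(2R)-2-methyl-10-phenyldecyl]-1,2-dioxane | C[C@H](CCCCCCCCc1ccccc1)C[C@]1(CI)C[C@H](C)C(OC)OO1
F4 | step 9 | (4R,5S,9R)-5,7,9-trimethyl-17-phenyl-7-[(triethylsilyl)peroxy]heptadec-1-en-4-ol | C=CC[C@@H](O)[C@@H](C)CC(C)(OO[Si](CC)(CC)CC)C[C@H](C)CCCCCCCCc1ccccc1
F5 | step 9 | (4R,5S,9R)-5,7,9-trimethyl-17-phenyl-7-[(triethylsilyl)peroxy]heptadec-1-en-4-yl methanesulfonate | C=CC[C@@H](OS(C)(=O)=O)[C@@H](C)CC(C)(OO[Si](CC)(CC)CC)C[C@H](C)CCCCCCCCc1ccccc1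
F6 | step 9 | (3S,4S,6R)-4,6-dimethyl-6-[(2R)-2-methyl-10-phenyldecyl]-3-(prop-2-en-1-yl)-1,2-dioxane | C[C@H](CCCCCCCCc1ccccc1)C[C@]1(C)C[C@H](C)[C@H](CC=C)OO1
F7 | step 9 | 2-[(3S,4S,6R)-4,6-dimethyl-6-[(2R)-2-methyl-10-phenyldecyl]-1,2-dioxan-3-yl]acetaldehyde | C[C@H](CCCCCCCCc1ccccc1)C[C@]1(C)C[C@H](C)[C@H](CC=O)OO1
F0 | step 10 | none | none
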